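At 60.0 h, the last reading of maple, target reads 15.4 % and substrate reads 0 %, so you take over a flask that looks finished.

| setting | maple | cedar | flask |
|---|---|---|---|
| substrate | 0.10 M | 0.10 M | 0.10 M |
| coupling partner | 0.13 M | 0.087 M | 0.130 M |
| temperature | 70 °C | 65 °C | 70 °C |
| remark | the very flask that is asked about, followed so far | run made earlier |  |
| time |  |  | 2.5 d |

| run | time / h | target / % | substrate / % |
|---|---|---|---|
| maple | 4.00 | 10.6 | 25.6 |
| maple | 12.0 | 14.2 | 5.4 |
| maple | 20.0 | 13.4 | 1.2 |
| maple | 30.0 | 13.6 | 0.7 |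
| maple | 50.0 | 13.5 | 0 |
| maple | 60.0 | 15.4 | 0 |
| cedar | 0.333 | 0.7 | 90.8 |
| cedar | 0.500 | 0.8 | 86.1 |
| cedar | 1.00 | 1.7 | 79.0 |
| cedar | 1.50 | 2.1 | 69.5 |
| cedar | 2.50 | 4.6 | 58.7 |
| cedar | 4.00 | 6.7 | 47.6 |

(standard deviation of a reading: 1 percentage point)

- what is taken out of target is counted as made
- the analysis behind the earlier runs scatters by 1 percentage point, standard deviation
- additions bring no volume worth counting

1. target, in percent of the substrate first charged, at 2.5 d
2. what to do for the largest gain in target; "none" if nothing gains more than 2 percentage points (dawn / summer / dusk / winter / none)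
3. target present, with what was taken out counted in, in percent of the substrate first charged, after dawn
4. target present, with what was taken out counted in, in percent of the substrate first charged, after summer

- dawn: at 2.5 d take out 90 % of the target then present, then wait 2.5 d
- summer: at 2.5 d add coupling partner, 50.0 % of the amount charged, then wait 2.5 d
- dusk: change nothing and wait 2.5 d more
- winter: at 2.5 d raise the temperature by 20 K, then wait 2.5 d

Don't work maple up yet. From 12.0 h on, target averages 14.0 %, so 86.0 % of the substrate stands in neither column, and that unseen material may still take up partner.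

Maple's plateau divided by its [coupling partner]/[substrate] of 1.30 gives 10.8 %, the yield per equivalent: target won per equivalent of partner charged. At 4.00 h the same ratio reads 8.15 % in maple and 7.70 % in cedar, close against a scatter of 1 percentage point, although cedar, at 65 °C, had turned over less substrate.

Expect about 14.0 % in maple when you come. Summer lifts maple to 1.95 equivalents, and your reckoning then gives 21.0 %, a gain above the margin of 2 points.

The forecast says 14 %, best none, dawn 14.1 %, summer 14.2 %, holding of the target that “it stalls because the substrate has run out”. On summer it parts from your reckoning.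

The flask gives 14.4 %; the best move is winter, worth 13 points, while dawn reaches 24.9 % and summer 22.2 %.

    substrate + coupling partner → intermediate A (k = 0.00106 L mol⁻¹ s⁻¹, Ea = 73.0 kJ mol⁻¹)
    substrate → intermediate B (k = 2.63 × 10⁻⁵ s⁻¹, Ea = 102 kJ mol⁻¹)
    target ⇌ isomer of the product (K = 2.80, k = 6.53 × 10⁻⁵ s⁻¹, Ea = 106 kJ mol⁻¹, ΔH = −44.0 kJ mol⁻¹)
    intermediate C ⇌ intermediate A (K = 12.9, k = 2.85 × 10⁻⁵ s⁻¹, Ea = 105 kJ mol⁻¹, ΔH = −90.0 kJ mol⁻¹)
    coupling partner + intermediate A → target (k = 6.45 × 10⁻⁴ L mol⁻¹ s⁻¹, Ea = 64.0 kJ mol⁻¹)
    coupling partner + intermediate B ⇌ intermediate C (K = 10.0 L mol⁻¹, k = 6.30 × 10⁻⁴ L mol⁻¹ s⁻¹, Ea = 75.0 kJ mol⁻¹, ΔH = −42.0 kJ mol⁻¹)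
    coupling partner ⇌ dormant form (K = 0.440, k = 3.95 × 10⁻⁵ s⁻¹, Ea = 111 kJ mol⁻¹, ΔH = 27.0 kJ mol⁻¹)
    (constants at 70 °C)

Target and isomer of the product relax into each other with a half-life of 2.17 h by this step, far shorter than the 2.5 d of the run. At 60.0 h maple holds 14.4 % target beside 39.1 % isomer of the product, and target is still made 1.23 times faster than it is used up, each step taken net. The yield per equivalent gave 21.0 % for summer, against 22.2 % computed. For a neighbour flask charged with 0.22 M of partner it gives 23.7 %; the computed result there is 24.2 %.

The readings were generated by integration on assumed constants; noise was put on by code.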